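**Strategy.** Everything rests on disconnecting the aryl ether bond O1–C8a of the pyran (ring C), so that ring A is the electrophile and the benzylic oxygen on C2 the nucleophile. The key step is an intramolecular SNAr: the C2 alkoxide of an acyclic (1R,2R) 3-(2-fluoroaryl)-2-benzyloxy-1-arylpropan-1-ol displaces fluoride at C8a, which the meta oxygens at C5 and C7 activate inductively. Since neither the C2–O nor the C3–O bond is broken, the syn diad (C3 from methyl (R)-glycidate, C2 from a chelation-controlled aryl Grignard addition) becomes the 2,3-cis chroman without epimerisation. Debenzylation, feruloylation at O3 and acidic removal of five methoxymethyl ethers complete the route.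

Key step: step 9

Assumption: compounds 1, 4, 9 and 17 are taken as commercially available; all phenols travel as methoxymethyl (MOM) ethers so that one acidic step frees them without touching the cinnamate double bond.

Step 1
Reactants: 1 5-fluorobenzene-1,3-diol
Product: 2 1-fluoro-3,5-bis(methoxymethoxy)benzene
Conditions: MOMCl (2.5 equiv), i-Pr2NEt (3 equiv), CH2Cl2, 0 °C to rt
Reagents that add atoms: chloromethyl methyl ether, COCCl
Why: Williamson-type O-alkylation of both phenols with the reactive α-chloro ether should give the bis-acetal, which is stable to the organometallic and strongly basic steps that follow.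

Step 2
Reactants: 2 1-fluoro-3,5-bis(methoxymethoxy)benzene
Product: 3 2-bromo-1-fluoro-3,5-bis(methoxymethoxy)benzene
Conditions: NBS (1.0 equiv), MeCN, 0 °C
Reagents that add atoms: N-bromosuccinimide, O=C1CCC(=O)N1Br
Why: electrophilic aromatic bromination should occur para to one acetal oxygen and ortho to the other, next to the small fluorine, since 5-substituted resorcinol diethers react at C4 rather than at the doubly flanked C2.

Step 3
Reactants: 3 2-bromo-1-fluoro-3,5-bis(methoxymethoxy)benzene; 4 methyl (2R)-oxirane-2-carboxylate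
Product: 6 methyl (2R)-3-[2-fluoro-4,6-bis(methoxymethoxy)phenyl]-2-hydroxypropanoate, via arylmagnesium chloride 5 (not isolated)
Conditions: i-PrMgCl·LiCl, THF, 0 °C; then CuI (10 mol %), 4, −40 to −20 °C; aq. NH4Cl
Reagents that add atoms: none
Why: bromine–magnesium exchange followed by copper-catalysed SN2 opening of the glycidate at its unsubstituted carbon should give the aryl lactate, the stereocenter (future C3) coming unchanged from the chiral-pool epoxide, while the low temperature keeps the ortho-fluoro Grignard reagent from eliminating to an aryne.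

Step 4
Reactants: 6 methyl (2R)-3-[2-fluoro-4,6-bis(methoxymethoxy)phenyl]-2-hydroxypropanoate
Product: 7 methyl (2R)-2-(benzyloxy)-3-[2-fluoro-4,6-bis(methoxymethoxy)phenyl]propanoate
Conditions: BnBr (1.5 equiv), Ag2O (1.5 equiv), CH2Cl2, rt, dark
Reagents that add atoms: benzyl bromide, BrCc1ccccc1
Why: silver-oxide-mediated Williamson etherification works without a strong base, so the α-alkoxy ester should not enolise, and it caps O3 as a non-migrating ether that can still chelate.

Step 5
Reactants: 7 methyl (2R)-2-(benzyloxy)-3-[2-fluoro-4,6-bis(methoxymethoxy)phenyl]propanoate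
Product: 8 (2R)-2-(benzyloxy)-3-[2-fluoro-4,6-bis(methoxymethoxy)phenyl]propanal
Conditions: i-Bu2AlH (1.1 equiv), CH2Cl2, −78 °C; MeOH, aq. potassium sodium tartrate
Reagents that add atoms: none
Why: partial reduction of an α-alkoxy ester should stop at the chelated aluminium hemiacetal at −78 °C and release the aldehyde on work-up; the aldehyde is used at once to avoid epimerisation.

Step 6
Reactants: 9 2-methoxybenzene-1,3-diol
Product: 10 2-methoxy-1,3-bis(methoxymethoxy)benzene
Conditions: MOMCl (2.5 equiv), i-Pr2NEt (3 equiv), CH2Cl2, 0 °C to rt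
Reagents that add atoms: chloromethyl methyl ether, COCCl
Why: the same Williamson-type acetal protection masks the two ring B phenols and leaves the 4′-methyl ether of the target in place.

Step 7
Reactants: 10 2-methoxy-1,3-bis(methoxymethoxy)benzene
Product: 12 5-iodo-2-methoxy-1,3-bis(methoxymethoxy)benzene, via arylboronic pinacol ester 11 (not isolated)
Conditions: [Ir(OMe)(cod)]2 (1.5 mol %), 4,4′-di-tert-butyl-2,2′-bipyridine (3 mol %), B2pin2 (0.6 equiv), THF, 80 °C; then CuI (10 mol %), 1,10-phenanthroline (20 mol %), KI (1.5 equiv), MeOH/H2O, air, 80 °C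
Reagents that add atoms: potassium iodide, [K+].[I-]; bis(pinacolato)diboron, CC1(C)OB(OC1(C)C)B1OC(C)(C)C(C)(C)O1 (its boron is present only in 11)
Why: sterically controlled iridium-catalysed C–H borylation should reach only the one C–H without an ortho substituent (C5), and copper-catalysed aerobic iododeboronation then gives the iodide under near-neutral conditions that spare the acetals.

Step 8
Reactants: 12 5-iodo-2-methoxy-1,3-bis(methoxymethoxy)benzene; 8 (2R)-2-(benzyloxy)-3-[2-fluoro-4,6-bis(methoxymethoxy)phenyl]propanal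
Product: 14 (1R,2R)-2-(benzyloxy)-3-[2-fluoro-4,6-bis(methoxymethoxy)phenyl]-1-[4-methoxy-3,5-bis(methoxymethoxy)phenyl]propan-1-ol, via arylmagnesium chloride 13 (not isolated)
Conditions: i-PrMgCl·LiCl, THF, 0 °C to rt; then added to 8 pre-complexed with MgBr2·OEt2 (1.5 equiv), CH2Cl2, −78 °C; aq. NH4Cl
Reagents that add atoms: none
Why: iodine–magnesium exchange and chelation-controlled 1,2-addition of the aryl Grignard reagent, in which magnesium bridges the aldehyde oxygen and the α-benzyloxy oxygen and the aryl group enters from the chelate face bearing H rather than CH2Ar, should set C1 as R (syn to the 2R centre), with the minor anti isomer removable by chromatography.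

Step 9
Reactants: 14 (1R,2R)-2-(benzyloxy)-3-[2-fluoro-4,6-bis(methoxymethoxy)phenyl]-1-[4-methoxy-3,5-bis(methoxymethoxy)phenyl]propan-1-ol
Product: 15 (2R,3R)-3-(benzyloxy)-5,7-bis(methoxymethoxy)-2-[4-methoxy-3,5-bis(methoxymethoxy)phenyl]-3,4-dihydro-2H-chromene
Conditions: KN(SiMe3)2 (1.1 equiv), 18-crown-6 (1.2 equiv), THF, 0 °C; then DMF, 60 °C
Reagents that add atoms: none
Why: The potassium alkoxide at C2 adds to the fluorine-bearing carbon of ring A (the future C8a) and fluoride leaves from the Meisenheimer-type adduct, an intramolecular addition–elimination SNAr that is the known alkoxide/fluoroarene route to chromans. Ring C closes in a 6-exo-trig mode. No stereocenter is formed: the C2–O and C3–O bonds stay intact, so the (1R,2R) syn diad of 14 is carried with retention into the 2,3-cis (2R,3R) chroman. The oxygens at C5 and C7 are meta to C8a, so they activate the C–F carbon inductively without donating into it, and the negative charge of the adduct sits on C4a, C6 and C8, none of which bears oxygen. The step needs selectivity for one oxygen and one arene carbon: O3 is capped as a non-migrating benzyl ether, which excludes closure to a five-membered ring, and fluoride is the only leaving group on ring A. Should an aryne arise by deprotonation next to fluorine, the tether would deliver the same product.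

Step 10
Reactants: 15 (2R,3R)-3-(benzyloxy)-5,7-bis(methoxymethoxy)-2-[4-methoxy-3,5-bis(methoxymethoxy)phenyl]-3,4-dihydro-2H-chromene
Product: 16 (2R,3R)-5,7-bis(methoxymethoxy)-2-[4-methoxy-3,5-bis(methoxymethoxy)phenyl]-3,4-dihydro-2H-chromen-3-ol
Conditions: H2 (1 atm), 10% Pd/C (palladium on carbon), EtOAc/MeOH, rt
Reagents that add atoms: none
Why: hydrogenolysis of the alkyl benzyl ether should free O3, while the aryl acetals and the cyclic benzylic C2–O1 ether are not cleaved under these neutral, low-pressure conditions.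

Step 11
Reactants: 17 ferulic acid, (E)-3-(4-hydroxy-3-methoxyphenyl)prop-2-enoic acid
Product: 19 (E)-3-[3-methoxy-4-(methoxymethoxy)phenyl]prop-2-enoic acid, via methoxymethyl ester 18 (not isolated)
Conditions: MOMCl (2.5 equiv), i-Pr2NEt (3 equiv), CH2Cl2, 0 °C to rt; then LiOH, THF/H2O, rt; cold aq. HCl to pH 3
Reagents that add atoms: chloromethyl methyl ether, COCCl
Why: exhaustive alkylation gives the aryl acetal and the methoxymethyl ester, and hydroxide then saponifies only the acylal-type ester, leaving the aryl acetal and the E-alkene.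

Step 12
Reactants: 16 (2R,3R)-5,7-bis(methoxymethoxy)-2-[4-methoxy-3,5-bis(methoxymethoxy)phenyl]-3,4-dihydro-2H-chromen-3-ol; 19 (E)-3-[3-methoxy-4-(methoxymethoxy)phenyl]prop-2-enoic acid
Product: 20 (2R,3R)-5,7-bis(methoxymethoxy)-2-[4-methoxy-3,5-bis(methoxymethoxy)phenyl]-3,4-dihydro-2H-chromen-3-yl (E)-3-[3-methoxy-4-(methoxymethoxy)phenyl]prop-2-enoate
Conditions: DCC (1.5 equiv), DMAP (0.3 equiv), CH2Cl2, 0 °C to rt
Reagents that add atoms: none
Why: Steglich esterification through the N-acylpyridinium ion should acylate the hindered axial secondary alcohol at O3 with retention, the phenol of the acid being masked so that it cannot self-condense.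

Step 13
Reactants: 20 (2R,3R)-5,7-bis(methoxymethoxy)-2-[4-methoxy-3,5-bis(methoxymethoxy)phenyl]-3,4-dihydro-2H-chromen-3-yl (E)-3-[3-methoxy-4-(methoxymethoxy)phenyl]prop-2-enoate
Product: 21 4′-O-methylepigallocatechin 3-O-ferulate, (2R,3R)-2-(3,5-dihydroxy-4-methoxyphenyl)-5,7-dihydroxy-3,4-dihydro-2H-chromen-3-yl (E)-3-(4-hydroxy-3-methoxyphenyl)prop-2-enoate
Conditions: HCl (1.25 M in MeOH)/THF, 0 °C to rt, argon
Reagents that add atoms: none
Why: acid-catalysed acetal exchange with methanol should remove all five aryl methoxymethyl groups much faster than the hindered cinnamate is transesterified, and the 4′-methyl ether blocks the quinone-methide pathway that would epimerise C2.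

**Compound list**

1 | 5-fluorobenzene-1,3-diol | Oc1cc(O)cc(F)c1 | starting material
2 | 1-fluoro-3,5-bis(methoxymethoxy)benzene | COCOc1cc(F)cc(OCOC)c1 | intermediate
3 | 2-bromo-1-fluoro-3,5-bis(methoxymethoxy)benzene | COCOc1cc(F)c(Br)c(OCOC)c1 | intermediate
4 | methyl (2R)-oxirane-2-carboxylate | COC(=O)[C@H]1CO1 | starting material
5 | [2-fluoro-4,6-bis(methoxymethoxy)phenyl]magnesium chloride | COCOc1cc(F)c([Mg]Cl)c(OCOC)c1 | intermediate (not isolated)
6 | methyl (2R)-3-[2-fluoro-4,6-bis(methoxymethoxy)phenyl]-2-hydroxypropanoate | COC(=O)[C@H](O)Cc1c(F)cc(OCOC)cc1OCOC | intermediate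
7 | methyl (2R)-2-(benzyloxy)-3-[2-fluoro-4,6-bis(methoxymethoxy)phenyl]propanoate | COC(=O)[C@H](OCc1ccccc1)Cc1c(F)cc(OCOC)cc1OCOC | intermediate
8 | (2R)-2-(benzyloxy)-3-[2-fluoro-4,6-bis(methoxymethoxy)phenyl]propanal | O=C[C@H](OCc1ccccc1)Cc1c(F)cc(OCOC)cc1OCOC | intermediate
9 | 2-methoxybenzene-1,3-diol | COc1c(O)cccc1O | starting material
10 | 2-methoxy-1,3-bis(methoxymethoxy)benzene | COCOc1cccc(OCOC)c1OC | intermediate
11 | 2-[4-methoxy-3,5-bis(methoxymethoxy)phenyl]-4,4,5,5-tetramethyl-1,3,2-dioxaborolane | COCOc1cc(B2OC(C)(C)C(C)(C)O2)cc(OCOC)c1OC | intermediate (not isolated)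
12 | 5-iodo-2-methoxy-1,3-bis(methoxymethoxy)benzene | COCOc1cc(I)cc(OCOC)c1OC | intermediate
13 | [4-methoxy-3,5-bis(methoxymethoxy)phenyl]magnesium chloride | COCOc1cc([Mg]Cl)cc(OCOC)c1OC | intermediate (not isolated)
14 | (1R,2R)-2-(benzyloxy)-3-[2-fluoro-4,6-bis(methoxymethoxy)phenyl]-1-[4-methoxy-3,5-bis(methoxymethoxy)phenyl]propan-1-ol | O[C@H](c1cc(OCOC)c(OC)c(OCOC)c1)[C@H](OCc1ccccc1)Cc1c(F)cc(OCOC)cc1OCOC | intermediate
15 | (2R,3R)-3-(benzyloxy)-5,7-bis(methoxymethoxy)-2-[4-methoxy-3,5-bis(methoxymethoxy)phenyl]-3,4-dihydro-2H-chromene | c1ccccc1CO[C@@H]1Cc2c(OCOC)cc(OCOC)cc2O[C@@H]1c1cc(OCOC)c(OC)c(OCOC)c1 | intermediate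
16 | (2R,3R)-5,7-bis(methoxymethoxy)-2-[4-methoxy-3,5-bis(methoxymethoxy)phenyl]-3,4-dihydro-2H-chromen-3-ol | O[C@@H]1Cc2c(OCOC)cc(OCOC)cc2O[C@@H]1c1cc(OCOC)c(OC)c(OCOC)c1 | intermediate
17 | ferulic acid, (E)-3-(4-hydroxy-3-methoxyphenyl)prop-2-enoic acid | COc1cc(/C=C/C(=O)O)ccc1O | starting material
18 | methoxymethyl (E)-3-[3-methoxy-4-(methoxymethoxy)phenyl]prop-2-enoate | COCOC(=O)/C=C/c1ccc(OCOC)c(OC)c1 | intermediate (not isolated)
19 | (E)-3-[3-methoxy-4-(methoxymethoxy)phenyl]prop-2-enoic acid | COCOc1ccc(/C=C/C(=O)O)cc1OC | intermediate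
20 | (2R,3R)-5,7-bis(methoxymethoxy)-2-[4-methoxy-3,5-bis(methoxymethoxy)phenyl]-3,4-dihydro-2H-chromen-3-yl (E)-3-[3-methoxy-4-(methoxymethoxy)phenyl]prop-2-enoate | COCOc1ccc(/C=C/C(=O)O[C@@H]2Cc3c(OCOC)cc(OCOC)cc3O[C@@H]2c2cc(OCOC)c(OC)c(OCOC)c2)cc1OC | intermediate
21 | 4′-O-methylepigallocatechin 3-O-ferulate | COc1cc(/C=C/C(=O)O[C@@H]2Cc3c(O)cc(O)cc3O[C@@H]2c2cc(O)c(OC)c(O)c2)ccc1O | target

**Step count.** Total: 13 steps. Longest linear sequence: 10 steps (steps 1, 2, 3, 4, 5, 8, 9, 10, 12, 13).

**Steps most likely to fail**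

Step 9. Fluoride displacement on the electron-rich ring may be slow, so that the alkoxide decomposes on prolonged heating before the ring closes. The fallback closes the same bond by elimination–addition instead of addition–elimination. Setting out from 14, lithium 2,2,6,6-tetramethylpiperidide (3 equiv, THF, −78 to 0 °C) should first form the lithium alkoxide and then remove the arene proton between fluorine and the acetal oxygen. Loss of LiF gives the aryne alkoxide intermediate F1. Its tethered oxygen can reach only the aryne carbon next to the benzylic carbon (6-exo), and protonation of the resulting aryl anion, which lies ortho to the C7 acetal oxygen, comes back to the route at 15. Aryne cyclisation by a tethered alkoxide is established chemistry, and C2 is again untouched.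

Step 8. Facial selectivity may erode if THF from the Grignard solution competes for magnesium and opens the chelate, and aldehyde 8 may partly epimerise before it is consumed. The fallback sets out from ester 7. MeNH(OMe)·HCl with i-PrMgCl (THF, −20 °C) should give the Weinreb amide F2, and addition of 13 should stop at the aryl ketone F3. Catalyst-controlled Noyori transfer hydrogenation (RuCl[(S,S)-TsDPEN](p-cymene), HCO2Na, H2O/MeOH, 40 °C) then sets C1; its known sense on aryl ketones of this type corresponds to the (1R) carbinol, which comes back to the route at 14.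

Step 13. During acetal cleavage the ferulate may be transesterified by acidic methanol, or formaldehyde equivalents may attack ring A. The fallback moves the acidic step in front of the esterification. Setting out from 16, HCl/MeOH should give 4′-O-methylepigallocatechin F4, with no ester present. TBSCl (4.4 equiv) with imidazole (DMF, 0 °C) should silylate the four phenols in preference to the axial secondary alcohol and give the tetrasilyl ether F5. Ferulic acid 17 is converted with TBSCl/imidazole into the bis-silyl derivative F6 and then with K2CO3 in MeOH/H2O into the silyl-protected acid F7. DCC/DMAP coupling of F5 with F7 gives the pentasilyl ester F8, and HF·pyridine (THF, 0 °C) removes the five aryl silyl ethers without touching ester or alkene, coming back to the route at 21.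

Further compounds
F1 | step 9 | (1R,2R)-2-(benzyloxy)-3-[2,3-didehydro-4,6-bis(methoxymethoxy)phenyl]-1-[4-methoxy-3,5-bis(methoxymethoxy)phenyl]propan-1-ol (aryne, present as its lithium alkoxide) | O[C@H](c1cc(OCOC)c(OC)c(OCOC)c1)[C@H](OCc1ccccc1)CC1=C(OCOC)C=C(OCOC)C#C1
F2 | step 8 | (2R)-2-(benzyloxy)-3-[2-fluoro-4,6-bis(methoxymethoxy)phenyl]-N-methoxy-N-methylpropanamide | CON(C)C(=O)[C@H](OCc1ccccc1)Cc1c(F)cc(OCOC)cc1OCOC
F3 | step 8 | (2R)-2-(benzyloxy)-3-[2-fluoro-4,6-bis(methoxymethoxy)phenyl]-1-[4-methoxy-3,5-bis(methoxymethoxy)phenyl]propan-1-one | O=C(c1cc(OCOC)c(OC)c(OCOC)c1)[C@H](OCc1ccccc1)Cc1c(F)cc(OCOC)cc1OCOC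
F4 | step 13 | 4′-O-methylepigallocatechin, (2R,3R)-2-(3,5-dihydroxy-4-methoxyphenyl)-3,4-dihydro-2H-chromene-3,5,7-triol | O[C@@H]1Cc2c(O)cc(O)cc2O[C@@H]1c1cc(O)c(OC)c(O)c1
F5 | step 13 | (2R,3R)-5,7-bis(tert-butyldimethylsilyloxy)-2-[3,5-bis(tert-butyldimethylsilyloxy)-4-methoxyphenyl]-3,4-dihydro-2H-chromen-3-ol | O[C@@H]1Cc2c(O[Si](C)(C)C(C)(C)C)cc(O[Si](C)(C)C(C)(C)C)cc2O[C@@H]1c1cc(O[Si](C)(C)C(C)(C)C)c(OC)c(O[Si](C)(C)C(C)(C)C)c1
F6 | step 13 | tert-butyldimethylsilyl (E)-3-[4-(tert-butyldimethylsilyloxy)-3-methoxyphenyl]prop-2-enoate | COc1cc(/C=C/C(=O)O[Si](C)(C)C(C)(C)C)ccc1O[Si](C)(C)C(C)(C)C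
F7 | step 13 | (E)-3-[4-(tert-butyldimethylsilyloxy)-3-methoxyphenyl]prop-2-enoic acid | COc1cc(/C=C/C(=O)O)ccc1O[Si](C)(C)C(C)(C)C
F8 | step 13 | (2R,3R)-5,7-bis(tert-butyldimethylsilyloxy)-2-[3,5-bis(tert-butyldimethylsilyloxy)-4-methoxyphenyl]-3,4-dihydro-2H-chromen-3-yl (E)-3-[4-(tert-butyldimethylsilyloxy)-3-methoxyphenyl]prop-2-enoate | COc1cc(/C=C/C(=O)O[C@@H]2Cc3c(O[Si](C)(C)C(C)(C)C)cc(O[Si](C)(C)C(C)(C)C)cc3O[C@@H]2c2cc(O[Si](C)(C)C(C)(C)C)c(OC)c(O[Si](C)(C)C(C)(C)C)c2)ccc1O[Si](C)(C)C(C)(C)C
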